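**Assumption:** the SMILES has no stereocentre. Each ring has only one substituent (OH) ortho to the biaryl axis, so the axis rotates freely at room temperature. The target is therefore treated as achiral, and no step needs stereocontrol.

## Retrosynthetic overview
1. Target 8 comes from one global hydrogenation (C=C saturation plus O-debenzylation) of the bis-cinnamic acid 6.
2. 6 is disconnected at C2–C3 of both side chains by a twofold Knoevenagel–Doebner (aldol-type) condensation, giving dialdehyde 3 and two malonic acid 4.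
3. 3 comes from O-benzylation of dehydrodivanillin 2, and 2 from C5–C5' oxidative phenol coupling of vanillin 1.
4. No ring is built. Both arenes come intact from vanillin; the biaryl bond is made first and the side chains second.

## Route

Step 1
Reactants: 1 vanillin (2 equiv in the equation)
Product: 2 dehydrodivanillin (6,6'-dihydroxy-5,5'-dimethoxy-[1,1'-biphenyl]-3,3'-dicarbaldehyde)
Conditions: Na2S2O8 (0.55 equiv per vanillin), FeSO4·7H2O (3 mol %), H2O, 50 °C, 3–5 d; filter the precipitate, wash with hot water
Reagents that add atoms: none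
Why: In this Fe(II)/persulfate oxidative phenol coupling the phenoxyl radical has its para position (CHO) and one ortho position (OMe) blocked, so only the C5–C5' bond can form, the insoluble dimer precipitates before it over-oxidises, and no stereocentre is created.

Step 2
Reactants: 2 dehydrodivanillin
Product: 3 6,6'-bis(benzyloxy)-5,5'-dimethoxy-[1,1'-biphenyl]-3,3'-dicarbaldehyde
Conditions: BnBr (3 equiv), K2CO3 (4 equiv), DMF, 70 °C, 12 h
Reagents that add atoms: benzyl bromide BrCc1ccccc1
Why: This Williamson ether synthesis on the non-enolisable dialdehyde makes the material soluble and masks the phenols, which as phenoxides would deactivate the aldehydes and let the 4-hydroxycinnamic acids decarboxylate in hot pyridine, and the benzyl groups cost no extra step because they fall off in step 4.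

Step 3
Reactants: 3 6,6'-bis(benzyloxy)-5,5'-dimethoxy-[1,1'-biphenyl]-3,3'-dicarbaldehyde; 4 malonic acid (5 equiv used, 2 equiv consumed)
Product: 6 (2E,2'E)-3,3'-[6,6'-bis(benzyloxy)-5,5'-dimethoxybiphenyl-3,3'-diyl]bis(prop-2-enoic acid), via bis(arylidenemalonic acid) 5 (not isolated)
Conditions: pyridine, piperidine (0.3 equiv), 80 °C then 110 °C, 5 h; pour into cold 2 M HCl, filter, recrystallise (AcOH or THF/EtOH)
Reagents that add atoms: none
Why: In this Knoevenagel–Doebner condensation the malonic acid enolate adds aldol-fashion to each aldehyde, dehydration and pyridine-promoted decarboxylation then give the thermodynamic E,E-diacid, excess malonic acid drives both ends to completion, and no stereocentre is formed (the alkene geometry is erased in step 4).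

Step 4
Reactants: 6 (2E,2'E)-3,3'-[6,6'-bis(benzyloxy)-5,5'-dimethoxybiphenyl-3,3'-diyl]bis(prop-2-enoic acid)
Product: 8 target 3,3'-(6,6'-dihydroxy-5,5'-dimethoxy-[1,1'-biphenyl]-3,3'-diyl)dipropanoic acid, via saturated bis(benzyl ether) diacid 7 (not isolated)
Conditions: H2 (1–3 atm), 10 % Pd/C (10 wt %), THF/EtOH 1:1, rt, 16 h; filter through Celite, crystallise
Reagents that add atoms: none
Why: This heterogeneous catalytic hydrogenation first saturates the cinnamic C=C bonds and then hydrogenolyses both aryl benzyl ethers, while the aryl methyl ethers, carboxylic acids and arenes are inert, and no stereocentre arises.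

## Compound list
1 | vanillin (4-hydroxy-3-methoxybenzaldehyde) | COc1cc(C=O)ccc1O | starting material
2 | dehydrodivanillin, 6,6'-dihydroxy-5,5'-dimethoxy-[1,1'-biphenyl]-3,3'-dicarbaldehyde | COc1cc(C=O)cc(-c2cc(C=O)cc(OC)c2O)c1O | intermediate
3 | 6,6'-bis(benzyloxy)-5,5'-dimethoxy-[1,1'-biphenyl]-3,3'-dicarbaldehyde | COc1cc(C=O)cc(c1OCc1ccccc1)-c1cc(C=O)cc(OC)c1OCc1ccccc1 | intermediate
4 | malonic acid | O=C(O)CC(=O)O | starting material
5 | bis(arylidenemalonic acid), 2,2'-{[6,6'-bis(benzyloxy)-5,5'-dimethoxybiphenyl-3,3'-diyl]dimethanylylidene}dimalonic acid | COc1cc(C=C(C(=O)O)C(=O)O)cc(c1OCc1ccccc1)-c1cc(C=C(C(=O)O)C(=O)O)cc(OC)c1OCc1ccccc1 | intermediate (not isolated)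
6 | (2E,2'E)-3,3'-[6,6'-bis(benzyloxy)-5,5'-dimethoxybiphenyl-3,3'-diyl]bis(prop-2-enoic acid) | COc1cc(/C=C/C(=O)O)cc(c1OCc1ccccc1)-c1cc(/C=C/C(=O)O)cc(OC)c1OCc1ccccc1 | intermediate
7 | 3,3'-[6,6'-bis(benzyloxy)-5,5'-dimethoxybiphenyl-3,3'-diyl]dipropanoic acid | COc1cc(CCC(=O)O)cc(c1OCc1ccccc1)-c1cc(CCC(=O)O)cc(OC)c1OCc1ccccc1 | intermediate (not isolated)
8 | 3,3'-(6,6'-dihydroxy-5,5'-dimethoxy-[1,1'-biphenyl]-3,3'-diyl)dipropanoic acid (CNP0122720.0) | COc1cc(CCC(=O)O)cc(-c2cc(CCC(=O)O)cc(OC)c2O)c1O | target

## Step count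
Total steps: 4. Longest linear sequence: 4.

## Three steps most likely to fail, each with a fallback

**Step 1 (radical coupling).** The risks are over-oxidation, oligomers, and an insoluble product that is hard to free of iron and vanillin. The fallback builds the biaryl by cross-coupling instead of radical chemistry. It sets out from 1 and comes back at 3, so it replaces steps 1 and 2. Vanillin 1 is iodinated ortho to the phenol (I2, KI, NaHCO3, H2O, rt) to give 5-iodovanillin F1. This is benzylated (BnBr, K2CO3, DMF, 60 °C) to 4-(benzyloxy)-3-iodo-5-methoxybenzaldehyde F2. Half of F2 undergoes Miyaura borylation (B2pin2, PdCl2(dppf), KOAc, dioxane, 90 °C) to the pinacol boronate 4-(benzyloxy)-3-methoxy-5-(4,4,5,5-tetramethyl-1,3,2-dioxaborolan-2-yl)benzaldehyde F3. Suzuki coupling of F3 with the other half of F2 (PdCl2(dppf) or Pd/SPhos, aq K2CO3, dioxane, 90 °C) gives 3.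

**Step 3 (double Knoevenagel–Doebner).** The risks are incomplete reaction at the second aldehyde, mixtures of mono and bis products, and poorly soluble acids. The fallback uses a more acidic C-nucleophile and moves the reduction ahead of the decarboxylation. It sets out from 3 and comes back at 7.
- Dialdehyde 3 is condensed with Meldrum's acid (2.3 equiv, cat. piperidine/AcOH, EtOH, rt to 50 °C). The bis(arylidene Meldrum's acid) 5,5'-{[6,6'-bis(benzyloxy)-5,5'-dimethoxybiphenyl-3,3'-diyl]dimethanylylidene}bis(2,2-dimethyl-1,3-dioxane-4,6-dione) F4 crystallises out.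
- Conjugate reduction (NaBH4, CH2Cl2/MeOH, 0 °C) gives the bis(benzyl Meldrum's acid) F5.
- Hydrolysis and decarboxylation (pyridine/H2O 10:1, reflux) delivers 7. In this case 7 is isolated and needs only the hydrogenolysis half of step 4.

**Step 4 (global hydrogenation).** The risk is that hydrogenolysis of the two flanked benzyl ethers stalls, so that 7 accumulates. The fallback replaces hydrogenolysis by acidolysis with a cation scavenger. It sets out from 7 and comes back at 8. The isolated 7 is treated with TFA and pentamethylbenzene (6 equiv) at rt to 40 °C. The electron-rich aryl benzyl ethers ionise, the benzyl cation is trapped by Friedel–Crafts alkylation of the scavenger, and the methyl ethers and acids are untouched. No new intermediate is made.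

## Further compounds
F1 | step 1 | 5-iodovanillin (4-hydroxy-3-iodo-5-methoxybenzaldehyde) | COc1cc(C=O)cc(I)c1O
F2 | step 1 | 4-(benzyloxy)-3-iodo-5-methoxybenzaldehyde | COc1cc(C=O)cc(I)c1OCc1ccccc1
F3 | step 1 | 4-(benzyloxy)-3-methoxy-5-(4,4,5,5-tetramethyl-1,3,2-dioxaborolan-2-yl)benzaldehyde | COc1cc(C=O)cc(B2OC(C)(C)C(C)(C)O2)c1OCc1ccccc1
F4 | step 3 | 5,5'-{[6,6'-bis(benzyloxy)-5,5'-dimethoxybiphenyl-3,3'-diyl]dimethanylylidene}bis(2,2-dimethyl-1,3-dioxane-4,6-dione) | COc1cc(C=C2C(=O)OC(C)(C)OC2=O)cc(c1OCc1ccccc1)-c1cc(C=C2C(=O)OC(C)(C)OC2=O)cc(OC)c1OCc1ccccc1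
F5 | step 3 | 5,5'-{[6,6'-bis(benzyloxy)-5,5'-dimethoxybiphenyl-3,3'-diyl]dimethanediyl}bis(2,2-dimethyl-1,3-dioxane-4,6-dione) | COc1cc(CC2C(=O)OC(C)(C)OC2=O)cc(c1OCc1ccccc1)-c1cc(CC2C(=O)OC(C)(C)OC2=O)cc(OC)c1OCc1ccccc1
F0 | step 4 | none | none
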